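**Overview**

1. Atoms are numbered along the target SMILES from left to right (C1 … O36). The plan rests on the cyclohexane ring C5–C6–C7–C8–C11–C31, trans-fused to the oxepane ring O4–C5–C31–C33–C34–C35–C2. Its axial tertiary carbinol C8 and the neighbouring C11, which carries linker carbon C12, form a β-hydroxy aldehyde once C12 is a formyl group, so C8–C11 is cut by an aldol transform to an oxepane keto aldehyde.
2. C12–C13 comes from Horner–Wittig olefination of the C12 aldehyde with the C13 phosphoryl carbanion of the hydroazulene half, followed by diimide reduction. A carbanion beside an oxirane would open it, so the C14–C16 epoxide is installed last, directed by the C18 hydroxyl.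
3. Left half: allylboration of pent-4-enal with neryl boronate sets C5 and C31, Shi epoxidation sets C35, a 7-endo ether closure gives the oxepane, and the aldol then closes the cyclohexane.
4. Right half: (R)-linalool supplies C25 and the cyclopentene by metathesis. Epoxide opening by lithiated isobutyronitrile sets C22 and brings C28/C14, hydroboration sets C21, and enone metathesis closes the seven-membered ring. Oxidative transposition and CBS reduction give the C14=C16 / C18 carbinol pattern.
5. Ring order: oxepane, then cyclohexane (left); cyclopentane, then cycloheptene (right); oxirane last.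

Key step: step 9

Assumption: (S)-TRIP is taken to deliver the allyl group to the Si face of pent-4-enal (the (R)-acid is known to favour Re-face attack of allyl pinacol boronates); if the sense proved opposite, the (R)-acid would be used.

**Route**

Step 1
Reactants: 1 neryl acetate
Product: 2 neryl pinacol boronate
Conditions: B2pin2, Ni(cod)2 (5 mol%), PCy3 (10 mol%), EtOAc, 25 °C
Reagents that add atoms: bis(pinacolato)diboron, CC1(C)OB(OC1(C)C)B1OC(C)(C)C(C)(C)O1
Why: Nickel-catalysed allylic borylation (π-allylnickel from the acetate, transmetallation from the diboron) should give the primary allylboronate with the Z geometry kept, because isomerisation would need σ-bonding at the tertiary allyl terminus.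

Step 2
Reactants: 2 neryl pinacol boronate; 3 pent-4-enal
Product: 5 (5R,6R)-6-ethenyl-6,10-dimethylundeca-1,9-dien-5-ol, via boronate ester 4 (not isolated)
Conditions: (S)-TRIP [(S)-3,3′-bis(2,4,6-triisopropylphenyl)-1,1′-binaphthyl-2,2′-diyl hydrogen phosphate] (5 mol%), 4 Å sieves, toluene, −30 °C; aqueous NaHCO3 work-up
Reagents that add atoms: none
Why: Chiral-phosphoric-acid-catalysed allylboration through a Zimmerman–Traxler chair should place methyl C32 (trans to boron in the Z-boronate) anti and the homoprenyl chain syn to the new hydroxyl, which fixes quaternary C31 relative to C5, while the acid selects the aldehyde face that makes C5 R.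

Step 3
Reactants: 5 (5R,6R)-6-ethenyl-6,10-dimethylundeca-1,9-dien-5-ol
Product: 6 (5R,6R)-8-[(2R)-3,3-dimethyloxiran-2-yl]-6-ethenyl-6-methyloct-1-en-5-ol
Conditions: D-fructose-derived Shi ketone (30 mol%), KHSO5 (Oxone), K2CO3, Bu4NHSO4, MeCN–dimethoxymethane–aqueous Na2B4O7 buffer (pH 10.5), 0 °C
Reagents that add atoms: potassium peroxymonosulfate, [K+].[O-]S(=O)(=O)OO
Why: Shi asymmetric epoxidation should oxidise only the electron-rich trisubstituted alkene (the two monosubstituted alkenes are poor dioxirane substrates) and set C35 as R by reagent control.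

Step 4
Reactants: 6 epoxy alcohol
Product: 7 (3R,6R,7R)-7-(but-3-en-1-yl)-6-ethenyl-2,2,6-trimethyloxepan-3-ol
Conditions: camphor-10-sulfonic acid (10 mol%), CH2Cl2, 0 °C
Reagents that add atoms: none
Why: Acid-catalysed intramolecular epoxide opening in the 7-endo-tet mode should let the C5 hydroxyl attack the tertiary, cation-stabilising epoxide carbon C2, which closes the oxepane and leaves the C35–O bond and its configuration untouched.

Step 5
Reactants: 7 oxepanol
Product: 8 tert-butyldimethylsilyl ether of 7
Conditions: TBSOTf, 2,6-lutidine, CH2Cl2, −78 → 0 °C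
Reagents that add atoms: tert-butyldimethylsilyl trifluoromethanesulfonate, CC(C)(C)[Si](C)(C)OS(=O)(=O)C(F)(F)F
Why: Silyl ether formation with the reactive triflate should protect the hindered secondary C35 hydroxyl that sits next to quaternary C2.

Step 6
Reactants: 8 silyl ether
Product: 9 methyl ketone 4-[(2R,3R,6R)-6-(tert-butyldimethylsilyloxy)-3-ethenyl-3,7,7-trimethyloxepan-2-yl]butan-2-one
Conditions: PdCl2 (10 mol%), CuCl (1 equiv), O2 (1 atm), DMF–H2O 7:1, 25 °C
Reagents that add atoms: water, O
Why: In this Tsuji–Wacker oxidation divalent palladium should bind the unhindered C8=C9 alkene much faster than the vinyl group on quaternary C31, and Markovnikov attack of water gives the C8 methyl ketone.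

Step 7
Reactants: 9 methyl ketone
Product: 10 diol (C8 epimers) with C8–OH and C12–OH
Conditions: BH3·THF (2.5 equiv), THF, 0 → 25 °C; then NaOH, H2O2
Reagents that add atoms: hydrogen peroxide, OO
Why: Hydroboration–oxidation should add boron anti-Markovnikov to the remaining vinyl group (C12–OH after oxidation) while the same reagent reduces the ketone, which saves a protection because both carbinols are reoxidised in the next step.

Step 8
Reactants: 10 diol
Product: 11 oxepane keto aldehyde 2-[(2R,3R,6R)-6-(tert-butyldimethylsilyloxy)-3,7,7-trimethyl-2-(3-oxobutyl)oxepan-3-yl]acetaldehyde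
Conditions: Dess–Martin periodinane (3 equiv), NaHCO3, CH2Cl2, 25 °C
Reagents that add atoms: none
Why: Dess–Martin oxidation of both alcohols under buffered, non-enolising conditions should give the keto aldehyde without touching the silyl ether.

Step 9
Reactants: 11 oxepane keto aldehyde
Product: 13 bicyclic β-hydroxy aldehyde (5R,8S,11R,31R,35R), via enamine 12 (not isolated)
Conditions: pyrrolidine (0.3 equiv), AcOH (0.3 equiv), THF–H2O 19:1, 25 °C, until the isomer composition no longer changes
Reagents that add atoms: none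
Why: Pyrrolidine condenses faster with the aldehyde than with the methyl ketone, and enamine 12 attacks the C8 ketone through a chair-like transition state (amine-catalysed enolexo aldol addition of a keto aldehyde is the known reaction type), after which hydrolysis releases the catalyst and 13. The C8–C11 bond closes the cyclohexane ring C5–C6–C7–C8–C11–C31 in the 6-(enolexo)-exo-trig mode, and the ring is trans-fused to the oxepane because the chains on C5 and C31 are trans. Since the C–C bond formation can revert and the enamine can re-form at C11, the outcome is under thermodynamic control and the three less stable C8/C11 isomers should be converted into the fourth. C11 is set by the equatorial preference of the formyl group beside quaternary C31, and C8 by the axial methyl C32, whose syn-axial repulsion forces methyl C9 equatorial and the hydroxyl axial, where it can also hold an O–H···O=C contact. The step needs aldehyde-enamine rather than ketone-enamine reactivity and must stop before loss of water; the slower enamine formation of the ketone and the neutral, water-containing, room-temperature medium should secure both.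

Step 10
Reactants: 13 bicyclic β-hydroxy aldehyde
Product: 14 C8 triethylsilyl ether of 13
Conditions: TESOTf, 2,6-lutidine, CH2Cl2, −78 → −20 °C
Reagents that add atoms: triethylsilyl trifluoromethanesulfonate, CC[Si](CC)(CC)OS(=O)(=O)C(F)(F)F
Why: Silylation of the tertiary axial C8 hydroxyl with the reactive triflate and a weak base at low temperature should block retro-aldol cleavage in the basic coupling step while leaving the aldehyde and C11 unchanged.

Step 11
Reactants: 15 (R)-(−)-linalool
Product: 16 (1R)-1-methylcyclopent-2-en-1-ol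
Conditions: RuCl2(=CHPh)(PCy3)(H2IMes) (second-generation Grubbs catalyst, 0.5 mol%), CH2Cl2, 40 °C
Reagents that add atoms: none
Why: Ring-closing olefin metathesis of the 1,6-diene with loss of isobutene should give the cyclopentenol, and the chiral-pool stereocentre C25 is not involved.

Step 12
Reactants: 16 (1R)-1-methylcyclopent-2-en-1-ol
Product: 17 (1S,2R,5S)-2-methyl-6-oxabicyclo[3.1.0]hexan-2-ol (epoxide cis to the hydroxyl)
Conditions: VO(acac)2 (2 mol%), t-BuOOH, toluene, 0 → 25 °C
Reagents that add atoms: tert-butyl hydroperoxide, CC(C)(C)OO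
Why: Hydroxyl-directed vanadium-catalysed epoxidation should deliver oxygen to the alkene face syn to the C25 hydroxyl.

Step 13
Reactants: 17 epoxy alcohol; 18 2-methylpropanenitrile
Product: 19 2-[(1S,2S,3R)-2,3-dihydroxy-3-methylcyclopentyl]-2-methylpropanenitrile
Conditions: 18 (2.4 equiv), LiN(iPr)2 (2.4 equiv), THF, −78 °C; then 17, −78 → 40 °C; aqueous NH4Cl
Reagents that add atoms: none
Why: SN2 epoxide opening by a metallated nitrile should occur at C22, remote from the quaternary alkoxide-bearing C25, with inversion, so that the new quaternary C28 ends anti to both oxygens, and a cis-epoxy alkoxide cannot undergo Payne rearrangement.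

Step 14
Reactants: 19 diol nitrile
Product: 20 2-[(1S,3R)-3-hydroxy-3-methyl-2-oxocyclopentyl]-2-methylpropanenitrile
Conditions: (COCl)2, DMSO, CH2Cl2, −78 °C; then Et3N, −78 → 0 °C
Reagents that add atoms: none
Why: Swern oxidation should oxidise only the secondary C21 hydroxyl (the tertiary one is inert) and is cold and non-acidic enough not to epimerise C22.

Step 15
Reactants: 20 hydroxy ketone
Product: 21 2-[(1S,3R)-3-hydroxy-3-methyl-2-methylidenecyclopentyl]-2-methylpropanenitrile
Conditions: Zn, CH2Br2, TiCl4, THF–CH2Cl2, 0 → 25 °C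
Reagents that add atoms: dibromomethane, BrCBr
Why: Takai–Lombardo methylenation uses a non-basic gem-dimetallic reagent that should methylenate the hindered, enolisable ketone without epimerising C22 and tolerates the free hydroxyl and the nitrile.

Step 16
Reactants: 21 methylidene compound
Product: 23 2-[(1R,2R,3R)-3-hydroxy-3-methyl-2-(prop-2-en-1-yl)cyclopentyl]-2-methylpropanenitrile, via alkylborane 22 (not isolated)
Conditions: 9-BBN (3 equiv), THF, 25 → 50 °C; then bromoethene, PdCl2(dppf) (5 mol%), aqueous K3PO4, DMF, 50 °C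
Reagents that add atoms: bromoethene, C=CBr
Why: Hydroboration followed by B-alkyl Suzuki–Miyaura coupling should work because 9-BBN approaches the exocyclic alkene from the face opposite the bulky 2-cyanopropan-2-yl group on C22 (the hydroxyl face), which puts hydrogen on C21 syn to the hydroxyl and C20 cis to the C22 side chain before the primary alkylborane is vinylated.

Step 17
Reactants: 23 allyl nitrile
Product: 25 2,4-dimethyl-4-[(1R,2R,3R)-3-hydroxy-3-methyl-2-(prop-2-en-1-yl)cyclopentyl]pent-1-en-3-one, via ketimine 24 (not isolated)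
Conditions: 2-bromopropene, t-BuLi, Et2O, −78 °C (isopropenyllithium, 3.5 equiv); then 23, −78 → 25 °C; then 1 M HCl, THF, 25 °C
Reagents that add atoms: 2-bromopropene, CC(Br)=C; water, O
Why: Addition of an alkenyllithium to the tertiary nitrile (no α-hydrogen) should stop at the N-lithio ketimine, and mild aqueous acid then hydrolyses ketimine 24 to the α-methyl enone.

Step 18
Reactants: 25 dienone
Product: 26 cis-fused bicyclic enone (C14 ketone, C16=C18 alkene, 21R,22R,25R)
Conditions: RuCl2(=CHPh)(PCy3)(H2IMes) (second-generation Grubbs catalyst, 5 mol%), CH2Cl2 (5 mM), 40 °C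
Reagents that add atoms: none
Why: Ring-closing metathesis between the allyl group and the 1,1-disubstituted enone alkene, helped by the cis arrangement of the two arms, should close the seven-membered ring C14–C16–C18–C20–C21–C22–C28 as an α-methyl cycloheptenone.

Step 19
Reactants: 26 bicyclic enone; 27 methyl(diphenyl)phosphine oxide
Product: 28 tertiary allylic alcohol carrying CH2P(O)Ph2 on C14 (C14 epimers)
Conditions: 27 (3 equiv), n-BuLi, THF, −78 °C; CeCl3; then 26, −78 → 0 °C
Reagents that add atoms: none
Why: 1,2-Addition of a phosphoryl-stabilised organocerium reagent (the first stage of a Horner–Wittig sequence) should take place at the hindered enone carbonyl without enolisation, the lithium alkoxide does not eliminate, and the configuration at C14 is lost in the next step.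

Step 20
Reactants: 28 tertiary allylic alcohol
Product: 29 transposed enone (C18 ketone, C14=C16 alkene, C13–P(O)Ph2)
Conditions: C5H5NH[CrO3Cl] (pyridinium chlorochromate, 4 equiv), NaOAc, 4 Å sieves, CH2Cl2, 25 °C
Reagents that add atoms: pyridinium chlorochromate, [O-][Cr](=O)(=O)Cl.c1cc[nH+]cc1
Why: In this Dauben-type oxidative 1,3-transposition the chromate ester of the tertiary allylic alcohol should undergo a [3,3] shift and oxidation, which moves oxygen to C18 and the double bond to C14=C16.

Step 21
Reactants: 29 transposed enone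
Product: 30 (18R)-allylic alcohol
Conditions: (S)-2-methyl-CBS-oxazaborolidine (0.5 equiv), BH3·SMe2, THF, −30 °C; MeOH quench
Reagents that add atoms: none
Why: In the Corey–Bakshi–Shibata reduction the fully substituted alkenyl side acts as the large group, so the (S)-catalyst should give the 18R carbinol by reagent control.

Step 22
Reactants: 30 allylic alcohol
Product: 31 bis(triethylsilyl) ether of 30
Conditions: TESOTf (3 equiv), 2,6-lutidine, CH2Cl2, −78 → 0 °C
Reagents that add atoms: triethylsilyl trifluoromethanesulfonate, CC[Si](CC)(CC)OS(=O)(=O)C(F)(F)F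
Why: Silylation of the secondary allylic and the tertiary hydroxyl with the reactive triflate should leave C13–H as the only acidic site for the coupling.

Step 23
Reactants: 31 allylic phosphine oxide; 14 silylated aldehyde
Product: 33 C12=C13 diene (E/Z mixture), via hydroxy phosphine oxide 32 (not isolated)
Conditions: 31 (1.2 equiv), n-BuLi, THF, −78 °C; 14, −78 → −20 °C; then KOt-Bu, 0 → 25 °C
Reagents that add atoms: none
Why: In this Horner–Wittig olefination the C13 carbanion should add through its α-carbon to the C12 aldehyde and the potassium alkoxide of 32 then loses diphenylphosphinate, the alkene geometry being irrelevant because the bond is reduced next and the C8 silyl ether blocking retro-aldol.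

Step 24
Reactants: 33 diene
Product: 34 fully silylated C14=C16 alkene with saturated C12–C13 linker
Conditions: 2-nitrobenzenesulfonyl hydrazide, Et3N, CH2Cl2, 25 °C
Reagents that add atoms: none
Why: Diimide reduction is highly sensitive to alkene substitution, so the 1,2-disubstituted C12=C13 bond should be saturated while the tetrasubstituted C14=C16 bond and the allylic C–O bond stay intact.

Step 25
Reactants: 34 silylated alkene
Product: 35 tetraol alkene (C8, C18, C25, C35 hydroxyls free)
Conditions: Bu4NF (10 equiv), THF, 50 °C; aqueous NH4Cl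
Reagents that add atoms: none
Why: Fluoride-mediated desilylation should remove the three triethylsilyl ethers and the tert-butyldimethylsilyl ether in one operation under conditions that do not ionise the allylic carbinol.

Step 26
Reactants: 35 tetraol alkene
Product: 36 CNP0203623.2 (target)
Conditions: VO(acac)2 (10 mol%), t-BuOOH, CH2Cl2, 0 °C
Reagents that add atoms: tert-butyl hydroperoxide, CC(C)(C)OO
Why: Vanadium-catalysed hydroxyl-directed epoxidation should oxidise the only alkene left, C14=C16, with oxygen delivered syn to the allylic C18 hydroxyl, which is the relative configuration of C14, C16 and C18 in the target.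

**Compound list**

1 | neryl acetate, (2Z)-3,7-dimethylocta-2,6-dien-1-yl acetate | CC(C)=CCC/C(C)=C\COC(C)=O | starting material
2 | neryl pinacol boronate, 2-[(2Z)-3,7-dimethylocta-2,6-dien-1-yl]-4,4,5,5-tetramethyl-1,3,2-dioxaborolane | CC(C)=CCC/C(C)=C\CB1OC(C)(C)C(C)(C)O1 | intermediate
3 | pent-4-enal | C=CCCC=O | starting material
4 | pinacol borate ester of alcohol 5 (O–B adduct of the allylboration) | CC1(C)OB(O[C@H](CCC=C)[C@@](C)(C=C)CCC=C(C)C)OC1(C)C | intermediate
5 | (5R,6R)-6-ethenyl-6,10-dimethylundeca-1,9-dien-5-ol | O[C@H](CCC=C)[C@@](C)(C=C)CCC=C(C)C | intermediate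
6 | (5R,6R)-8-[(2R)-3,3-dimethyloxiran-2-yl]-6-ethenyl-6-methyloct-1-en-5-ol | O[C@H](CCC=C)[C@@](C)(C=C)CC[C@H]1OC1(C)C | intermediate
7 | (3R,6R,7R)-7-(but-3-en-1-yl)-6-ethenyl-2,2,6-trimethyloxepan-3-ol | CC1(C)O[C@H](CCC=C)[C@@](C)(C=C)CC[C@H]1O | intermediate
8 | tert-butyldimethylsilyl ether of 7 | CC1(C)O[C@H](CCC=C)[C@@](C)(C=C)CC[C@H]1O[Si](C)(C)C(C)(C)C | intermediate
9 | 4-[(2R,3R,6R)-6-(tert-butyldimethylsilyloxy)-3-ethenyl-3,7,7-trimethyloxepan-2-yl]butan-2-one | CC1(C)O[C@H](CCC(C)=O)[C@@](C)(C=C)CC[C@H]1O[Si](C)(C)C(C)(C)C | intermediate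
10 | 4-[(2R,3R,6R)-6-(tert-butyldimethylsilyloxy)-3-(2-hydroxyethyl)-3,7,7-trimethyloxepan-2-yl]butan-2-ol, C8 epimers | CC1(C)O[C@H](CCC(C)O)[C@@](C)(CCO)CC[C@H]1O[Si](C)(C)C(C)(C)C | intermediate
11 | oxepane keto aldehyde, 2-[(2R,3R,6R)-6-(tert-butyldimethylsilyloxy)-3,7,7-trimethyl-2-(3-oxobutyl)oxepan-3-yl]acetaldehyde | CC1(C)O[C@H](CCC(C)=O)[C@@](C)(CC=O)CC[C@H]1O[Si](C)(C)C(C)(C)C | intermediate
12 | pyrrolidine enamine of 11 at C11=C12 | CC1(C)O[C@H](CCC(C)=O)[C@@](C)(/C=C/N2CCCC2)CC[C@H]1O[Si](C)(C)C(C)(C)C | intermediate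
13 | bicyclic β-hydroxy aldehyde: trans-fused oxepane–cyclohexane, axial C8–OH syn to C32, equatorial C11–CHO, C35–OTBS (5R,8S,11R,31R,35R) | CC1(C)O[C@@H]2CC[C@](C)(O)[C@H](C=O)[C@@]2(C)CC[C@H]1O[Si](C)(C)C(C)(C)C | intermediate
14 | C8 triethylsilyl ether of 13 | CC1(C)O[C@@H]2CC[C@](C)(O[Si](CC)(CC)CC)[C@H](C=O)[C@@]2(C)CC[C@H]1O[Si](C)(C)C(C)(C)C | intermediate
15 | (R)-(−)-linalool, (3R)-3,7-dimethylocta-1,6-dien-3-ol | C=C[C@](C)(O)CCC=C(C)C | starting material
16 | (1R)-1-methylcyclopent-2-en-1-ol | C[C@]1(O)C=CCC1 | intermediate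
17 | (1S,2R,5S)-2-methyl-6-oxabicyclo[3.1.0]hexan-2-ol, epoxide cis to OH | C[C@]1(O)[C@H]2O[C@H]2CC1 | intermediate
18 | 2-methylpropanenitrile (isobutyronitrile) | CC(C)C#N | starting material
19 | 2-[(1S,2S,3R)-2,3-dihydroxy-3-methylcyclopentyl]-2-methylpropanenitrile | C[C@]1(O)[C@@H](O)[C@H](C(C)(C)C#N)CC1 | intermediate
20 | 2-[(1S,3R)-3-hydroxy-3-methyl-2-oxocyclopentyl]-2-methylpropanenitrile | C[C@]1(O)C(=O)[C@H](C(C)(C)C#N)CC1 | intermediate
21 | 2-[(1S,3R)-3-hydroxy-3-methyl-2-methylidenecyclopentyl]-2-methylpropanenitrile | C[C@]1(O)C(=C)[C@H](C(C)(C)C#N)CC1 | intermediate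
22 | B-alkyl-9-borabicyclo[3.3.1]nonane from 21 (boron on C20, H on C21 syn to OH; hydroxyl drawn free) | C[C@]1(O)[C@H](CB2C3CCCC2CCC3)[C@H](C(C)(C)C#N)CC1 | intermediate
23 | 2-[(1R,2R,3R)-3-hydroxy-3-methyl-2-(prop-2-en-1-yl)cyclopentyl]-2-methylpropanenitrile | C[C@]1(O)[C@H](CC=C)[C@H](C(C)(C)C#N)CC1 | intermediate
24 | N–H ketimine of 25 | C[C@]1(O)[C@H](CC=C)[C@H](C(C)(C)C(=N)C(C)=C)CC1 | intermediate
25 | 2,4-dimethyl-4-[(1R,2R,3R)-3-hydroxy-3-methyl-2-(prop-2-en-1-yl)cyclopentyl]pent-1-en-3-one | C[C@]1(O)[C@H](CC=C)[C@H](C(C)(C)C(=O)C(C)=C)CC1 | intermediate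
26 | cis-fused bicyclo[5.3.0] enone: C14 ketone, C16(Me)=C18, gem-dimethyl C28, C25 methyl carbinol with OH syn to both ring-fusion hydrogens (21R,22R,25R) | O=C1C(C)=CC[C@@H]2[C@@H](CC[C@@]2(C)O)C1(C)C | intermediate
27 | methyl(diphenyl)phosphine oxide | CP(=O)(c1ccccc1)c1ccccc1 | starting material
28 | tertiary allylic alcohol: 26 with OH and CH2P(O)Ph2 on C14, C14 epimers | OC1(CP(=O)(c3ccccc3)c3ccccc3)C(C)=CC[C@@H]2[C@@H](CC[C@@]2(C)O)C1(C)C | intermediate
29 | transposed enone: C18 ketone, C14=C16, diphenylphosphorylmethyl (C13) on C14 | O=C1C[C@@H]2[C@@H](CC[C@@]2(C)O)C(C)(C)C(CP(=O)(c3ccccc3)c3ccccc3)=C1C | intermediate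
30 | (18R)-allylic alcohol of 29; C18–OH on the face of the ring-fusion hydrogens | O=P(CC1=C(C)[C@H](O)C[C@@H]2[C@@H](CC[C@@]2(C)O)C1(C)C)(c1ccccc1)c1ccccc1 | intermediate
31 | C18,C25 bis(triethylsilyl) ether of 30 | O=P(CC1=C(C)[C@H](O[Si](CC)(CC)CC)C[C@@H]2[C@@H](CC[C@@]2(C)O[Si](CC)(CC)CC)C1(C)C)(c1ccccc1)c1ccccc1 | intermediate
32 | β-hydroxy phosphine oxide adduct of 31 and 14 (C12–OH, C13–P(O)Ph2; isomer mixture) | CC1(C)O[C@@H]2CC[C@](C)(O[Si](CC)(CC)CC)[C@H](C(O)C(C3=C(C)[C@H](O[Si](CC)(CC)CC)C[C@@H]4[C@@H](CC[C@@]4(C)O[Si](CC)(CC)CC)C3(C)C)P(=O)(c3ccccc3)c3ccccc3)[C@@]2(C)CC[C@H]1O[Si](C)(C)C(C)(C)C | intermediate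
33 | C12=C13, C14=C16 diene, fully silylated (E/Z mixture at C12=C13) | CC1(C)O[C@@H]2CC[C@](C)(O[Si](CC)(CC)CC)[C@H](C=CC3=C(C)[C@H](O[Si](CC)(CC)CC)C[C@@H]4[C@@H](CC[C@@]4(C)O[Si](CC)(CC)CC)C3(C)C)[C@@]2(C)CC[C@H]1O[Si](C)(C)C(C)(C)C | intermediate
34 | fully silylated C14=C16 alkene with saturated C12–C13 linker | CC1(C)O[C@@H]2CC[C@](C)(O[Si](CC)(CC)CC)[C@H](CCC3=C(C)[C@H](O[Si](CC)(CC)CC)C[C@@H]4[C@@H](CC[C@@]4(C)O[Si](CC)(CC)CC)C3(C)C)[C@@]2(C)CC[C@H]1O[Si](C)(C)C(C)(C)C | intermediate
35 | tetraol alkene (target lacking the epoxide oxygen) | CC1(C)O[C@@H]2CC[C@](C)(O)[C@H](CCC3=C(C)[C@H](O)C[C@@H]4[C@@H](CC[C@@]4(C)O)C3(C)C)[C@@]2(C)CC[C@H]1O | intermediate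
36 | CNP0203623.2 | CC1(C)O[C@@H]2CC[C@](C)(O)[C@H](CC[C@@]34O[C@]3(C)[C@H](O)C[C@@H]3[C@@H](CC[C@@]3(C)O)C4(C)C)[C@@]2(C)CC[C@H]1O | target

**Step count and risks**

Total step count: 26 (steps 1–10 to aldehyde 14, steps 11–22 to phosphine oxide 31, steps 23–26 after the union).
Longest linear sequence: 16 steps (15 → 36, steps 11–26); the left branch from 1 is 14 steps.

The three steps most likely to fail:

1. Step 9 (key aldol). The ring closure may be followed by loss of water to the conjugated enal, the ketone enamine may close C7 onto C12 instead, or equilibration may stop short and leave C8/C11 epimers. Fallback, setting out from 11 and returning at 13: organocatalytic α-chlorination of the aldehyde (N-chlorosuccinimide, L-prolinamide 10 mol%, CH2Cl2, 0 °C) gives the α-chloro keto aldehyde F1. SmI2 (2.2 equiv) in THF at −78 °C then reduces the C–Cl bond to a samarium enolate located only at C11–C12. This adds irreversibly to the C8 ketone in a Reformatsky-type closure through the chair that keeps methyl C9 away from axial C32, giving 13. An irreversible metal-enolate addition thus replaces reversible enamine catalysis.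

2. Step 4 (oxepane closure). The hydroxyl may open the epoxide in the 6-exo sense at C35 to a tetrahydropyran, or the acid may rearrange the epoxide before ring closure. Fallback, setting out from 5 and returning at 7: Hg(OCOCF3)2 in MeNO2 at −20 °C, then aqueous NaCl, effects Markovnikov oxymercuration of the trisubstituted alkene by the C5 hydroxyl and closes the oxepane as the oxepan-3-ylmercury chloride F2. NaBH4 under O2 in DMF replaces mercury by hydroxyl to give the oxepan-3-ol epimer mixture F3. Dess–Martin periodinane gives the oxepan-3-one F4. (S)-2-methyl-CBS-oxazaborolidine with catecholborane in toluene at −78 °C (no free borane, so the terminal alkenes survive) sets C35 as R and returns 7.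

3. Step 23 (Horner–Wittig union). Addition of the bulky carbanion to the doubly flanked aldehyde may be slow, so that enolisation at C11 with loss of the C8 silyloxy group, or vinylogous loss of the C18 silyloxy group from the carbanion, takes over. Fallback, setting out from 14 and returning at 34:
   - Methylenation (Ph3PCH3Br, KOt-Bu, THF) gives the C12=C13 vinyl compound F5.
   - 9-BBN, then NaOH/H2O2, gives the primary alcohol F6.
   - I2, PPh3 and imidazole give the primary iodide F7.
   - Enone 26 is silylated (TESOTf, 2,6-lutidine) to its triethylsilyl ether F8.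
   - t-BuLi (Et2O, −78 °C) converts F7 into the alkyllithium, which after transmetallation with CeCl3 adds to the carbonyl of F8 to give the tertiary allylic alcohol F9.
   - Pyridinium chlorochromate effects oxidative 1,3-transposition to the coupled enone F10.
   - (S)-2-methyl-CBS-oxazaborolidine with BH3·SMe2 gives the 18R allylic alcohol F11.
   - TESOTf/2,6-lutidine returns 34.
   
   Here the union is a carbonyl addition forming C13–C14, so neither the olefination nor the diimide reduction is needed.

Further compounds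
F1 | step 9 | α-chloro keto aldehyde (11 chlorinated at C11, epimers) | CC1(C)O[C@H](CCC(C)=O)[C@@](C)(C(Cl)C=O)CC[C@H]1O[Si](C)(C)C(C)(C)C
F2 | step 4 | oxepan-3-ylmercury chloride (C35–HgCl) | CC1(C)O[C@H](CCC=C)[C@@](C)(C=C)CCC1[Hg]Cl
F3 | step 4 | oxepan-3-ol, C35 epimer mixture | CC1(C)O[C@H](CCC=C)[C@@](C)(C=C)CCC1O
F4 | step 4 | oxepan-3-one | CC1(C)O[C@H](CCC=C)[C@@](C)(C=C)CCC1=O
F5 | step 23 | C12=C13 vinyl compound from 14 | CC1(C)O[C@@H]2CC[C@](C)(O[Si](CC)(CC)CC)[C@H](C=C)[C@@]2(C)CC[C@H]1O[Si](C)(C)C(C)(C)C
F6 | step 23 | C13 primary alcohol | CC1(C)O[C@@H]2CC[C@](C)(O[Si](CC)(CC)CC)[C@H](CCO)[C@@]2(C)CC[C@H]1O[Si](C)(C)C(C)(C)C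
F7 | step 23 | C13 primary iodide | CC1(C)O[C@@H]2CC[C@](C)(O[Si](CC)(CC)CC)[C@H](CCI)[C@@]2(C)CC[C@H]1O[Si](C)(C)C(C)(C)C
F8 | step 23 | triethylsilyl ether of enone 26 | O=C1C(C)=CC[C@@H]2[C@@H](CC[C@@]2(C)O[Si](CC)(CC)CC)C1(C)C
F9 | step 23 | coupled tertiary allylic alcohol (C14–OH, C14 epimers) | CC1(C)O[C@@H]2CC[C@](C)(O[Si](CC)(CC)CC)[C@H](CCC3(O)C(C)=CC[C@@H]4[C@@H](CC[C@@]4(C)O[Si](CC)(CC)CC)C3(C)C)[C@@]2(C)CC[C@H]1O[Si](C)(C)C(C)(C)C
F10 | step 23 | coupled enone (C18 ketone, C14=C16) | CC1(C)O[C@@H]2CC[C@](C)(O[Si](CC)(CC)CC)[C@H](CCC3=C(C)C(=O)C[C@@H]4[C@@H](CC[C@@]4(C)O[Si](CC)(CC)CC)C3(C)C)[C@@]2(C)CC[C@H]1O[Si](C)(C)C(C)(C)C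
F11 | step 23 | coupled (18R)-allylic alcohol | CC1(C)O[C@@H]2CC[C@](C)(O[Si](CC)(CC)CC)[C@H](CCC3=C(C)[C@H](O)C[C@@H]4[C@@H](CC[C@@]4(C)O[Si](CC)(CC)CC)C3(C)C)[C@@]2(C)CC[C@H]1O[Si](C)(C)C(C)(C)C
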